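**Direct plan and its weak points**

A direct plan would acetylate 1,2,3,5-tetramethoxybenzene A1 with AcCl/AlCl3 and let excess AlCl3 remove one ortho-methyl group, giving 2'-hydroxy-3',4',6'-trimethoxyacetophenone A2.
Condensation of A2 with 2,4-dimethoxybenzaldehyde A3 would give (E)-2'-hydroxy-2,4,3',4',6'-pentamethoxychalcone A4, I2/DMSO would close and dehydrogenate ring C to 2',4',5,7,8-pentamethoxyflavone A5, and BCl3 would finally cleave the 5-OMe to the target.
- The Friedel–Crafts acylation of A1 with in-situ O-demethylation would be weak: the whole 7,8- versus 6,7-oxygenation pattern of ring A would rest on which of the two methoxy groups flanking the ketone is cleaved, and the isomers of A2 would be hard to tell apart.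
- The final BCl3 demethylation of A5 would be weak: O5 would be methylated only to be unmasked again, with four other aryl methyl ethers exposed to a Lewis acid and a risk of Wessely–Moser isomerisation of the 5-hydroxy-7,8-dioxygenated chromone.
- The I2/DMSO oxidative cyclisation of A4 at 130 °C would be weak: hot iodine on two very electron-rich rings would risk ring iodination and aurone formation.

**Retrosynthetic overview of the new route**

Ring A carries C5–OH and C8–OMe para to each other, with C6–H and C7–OMe between them. This is the hydroquinone monomethyl ether pattern that a 4-aryl-4-methoxycyclobutenone gives on thermal ring expansion (Moore rearrangement).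
The target is cut at C4a–C5 (formed in the key step) and at C8–C8a (pyranonyl Grignard reagent plus methyl semisquarate).
Ring C is made first, as 2-(2,4-dimethoxyphenyl)-4H-pyran-4-one; ring A is grown onto its C5=C6 bond last.
Every oxygen of ring A is placed by connectivity, so no selective ether cleavage, no methyl-on/methyl-off at O5 and no oxidative cyclisation is needed; the last step is a reagent-free isomerisation.

Key step: step 6

Remark: the target is achiral; the stereocentres met on the way (C4 of 8, 11 and 12, C4a of 14) would form racemic and are erased. Dione 9 is moisture-sensitive and would be used directly.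

**Step 1**
Reactants: 1 (E)-4-methoxybut-3-en-2-one; 2 2,4-dimethoxybenzoyl chloride
Product: 4 2-(2,4-dimethoxyphenyl)-4H-pyran-4-one, via 1-(2,4-dimethoxyphenyl)-5-methoxypent-4-ene-1,3-dione 3 (not isolated)
Conditions: 1 (2.2 eq), LiN(SiMe3)2 (2.2 eq), THF, −78 °C; 2 (1.0 eq), −78 → 0 °C; 1 M HCl work-up; then CF3CO2H, PhMe, rt
Reagents that add atoms: none
Why: γ-pyrone synthesis by enolate C-acylation and acid cyclisation, in which the kinetic lithium enolate of 1 is acylated by 2 to diketone 3 (the second equivalent of enolate takes up its acidic proton) and the enol oxygen of 3 then adds to the β-methoxy enone and expels methanol.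

**Step 2**
Reactants: 4 2-(2,4-dimethoxyphenyl)-4H-pyran-4-one
Product: 6 2-(2,4-dimethoxyphenyl)-6-iodo-4H-pyran-4-one, via [6-(2,4-dimethoxyphenyl)-4-oxo-4H-pyran-2-yl]zinc chloride 5 (not isolated)
Conditions: TMPZnCl·LiCl (1.3 eq, TMP = 2,2,6,6-tetramethylpiperidide, no added MgCl2 or BF3·OEt2), THF, 0 → 25 °C; then I2 (1.5 eq), 0 °C; aq Na2S2O3
Reagents that add atoms: iodine, II
Why: directed zincation with TMPZnCl·LiCl, which on chromone-type rings should remove the most acidic ring hydrogen, the one on the carbon bound to the ring oxygen (here C6), followed by iodinolysis of the C–Zn bond; the mild base should leave the carbonyl-flanking positions and the dimethoxyphenyl ring untouched.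

**Step 3**
Reactants: 7 dimethyl squarate (3,4-dimethoxycyclobut-3-ene-1,2-dione)
Product: 9 3-methoxycyclobut-3-ene-1,2-dione, via 4-hydroxy-2,3-dimethoxycyclobut-2-en-1-one 8 (not isolated)
Conditions: LiAlH(Ot-Bu)3 (1.0 eq), THF, −78 °C; 1 M HCl quench; then conc. HCl (cat.), CH2Cl2, rt
Reagents that add atoms: none
Why: mono-1,2-reduction of one of the two equivalent squarate carbonyls by LiAlH(Ot-Bu)3, then the standard acid-promoted transposition of the 4-hydroxy-2,3-dialkoxycyclobutenone (ionisation of the carbinol, water capture at the distal alkoxy carbon, loss of methanol) to the alkoxycyclobutenedione.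

**Step 4**
Reactants: 6 2-(2,4-dimethoxyphenyl)-6-iodo-4H-pyran-4-one; 9 3-methoxycyclobut-3-ene-1,2-dione
Product: 11 4-[6-(2,4-dimethoxyphenyl)-4-oxo-4H-pyran-2-yl]-4-hydroxy-3-methoxycyclobut-2-en-1-one, via [6-(2,4-dimethoxyphenyl)-4-oxo-4H-pyran-2-yl]magnesium chloride 10 (not isolated)
Conditions: 6, i-PrMgCl·LiCl (1.05 eq), THF, −78 °C, 20 min; cannulation into 9 (1.3 eq), THF, −78 °C; aq NH4Cl, −78 °C → rt
Reagents that add atoms: none
Why: iodine–magnesium exchange on the electron-poor alkenyl iodide, then Grignard 1,2-addition to the cyclobutenedione at the carbonyl next to the methoxy-bearing carbon, the other carbonyl being deactivated as a vinylogous ester; the new quaternary carbinol centre forms racemic and is erased in step 6.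

**Step 5**
Reactants: 11 4-[6-(2,4-dimethoxyphenyl)-4-oxo-4H-pyran-2-yl]-4-hydroxy-3-methoxycyclobut-2-en-1-one
Product: 12 4-[6-(2,4-dimethoxyphenyl)-4-oxo-4H-pyran-2-yl]-3,4-dimethoxycyclobut-2-en-1-one
Conditions: MeI (10 eq), Ag2O (2 eq), 4 Å MS, MeCN, rt, dark
Reagents that add atoms: iodomethane, CI
Why: Ag2O-mediated O-methylation (Purdie conditions) of the tertiary cyclobutenol, the usual way to cap such carbinols without strong base; this methyl group becomes the 8-OMe of the target.

**Step 6**
Reactants: 12 4-[6-(2,4-dimethoxyphenyl)-4-oxo-4H-pyran-2-yl]-3,4-dimethoxycyclobut-2-en-1-one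
Product: 15 5-hydroxy-2',4',7,8-tetramethoxyflavone, via (3Z)-3,4-dimethoxy-4-(pyranonyl)buta-1,3-dien-1-one 13 (not isolated), via 2-(2,4-dimethoxyphenyl)-7,8-dimethoxy-4aH-chromene-4,5-dione 14 (not isolated)
Conditions: degassed p-xylene (0.01 M), 138 °C, 2 h, Ar
Reagents that add atoms: none
Why: Heating should open the cyclobutenone by conrotatory four-electron electrocyclic ring opening, the 4-methoxy group rotating outward (torquoselectivity of donor substituents) so that the pyranonyl group sits cis to the ketene in (3Z)-vinylketene 13. Disrotatory six-electron electrocyclisation between the ketene carbon and pyranone C5, the nucleophilic carbon of the ring enol ether, should then form the C4a–C5 bond and close ring A as dienone 14, whose 4a-hydrogen lies between two carbonyl groups and is lost by enolisation to the phenol hydrogen-bonded to C4=O. The closest known reaction type is the Moore rearrangement of 4-aryl- and 4-heteroaryl-4-alkoxycyclobutenones to hydroquinone monoethers. No stereocentre remains, since the racemic quaternary centre of 12 and the transient C4a centre of 14 are erased on aromatisation. The regiochemistry needs no selectivity because connectivity fixes it (ketene carbon becomes C5–OH, C2–H becomes C6–H, C3–OMe becomes C7–OMe, C4–OMe becomes C8–OMe); the step does need ring closure to outrun ketene dimerisation, which high dilution and the absence of nucleophiles should secure.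

**Compound list**

1 | (E)-4-methoxybut-3-en-2-one | CO/C=C/C(C)=O | starting material
2 | 2,4-dimethoxybenzoyl chloride | COc1ccc(C(=O)Cl)c(OC)c1 | starting material
3 | (4E)-1-(2,4-dimethoxyphenyl)-5-methoxypent-4-ene-1,3-dione (not isolated) | CO/C=C/C(=O)CC(=O)c1ccc(OC)cc1OC | intermediate
4 | 2-(2,4-dimethoxyphenyl)-4H-pyran-4-one | COc1ccc(-c2cc(=O)cco2)c(OC)c1 | intermediate
5 | [6-(2,4-dimethoxyphenyl)-4-oxo-4H-pyran-2-yl]zinc chloride (not isolated) | COc1ccc(-c2cc(=O)cc([Zn]Cl)o2)c(OC)c1 | intermediate
6 | 2-(2,4-dimethoxyphenyl)-6-iodo-4H-pyran-4-one | COc1ccc(-c2cc(=O)cc(I)o2)c(OC)c1 | intermediate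
7 | dimethyl squarate, 3,4-dimethoxycyclobut-3-ene-1,2-dione | COC1=C(OC)C(=O)C1=O | starting material
8 | 4-hydroxy-2,3-dimethoxycyclobut-2-en-1-one, racemic (not isolated) | COC1=C(OC)C(O)C1=O | intermediate
9 | 3-methoxycyclobut-3-ene-1,2-dione (methyl semisquarate) | COC1=CC(=O)C1=O | intermediate
10 | [6-(2,4-dimethoxyphenyl)-4-oxo-4H-pyran-2-yl]magnesium chloride (not isolated) | COc1ccc(-c2cc(=O)cc([Mg]Cl)o2)c(OC)c1 | intermediate
11 | 4-[6-(2,4-dimethoxyphenyl)-4-oxo-4H-pyran-2-yl]-4-hydroxy-3-methoxycyclobut-2-en-1-one, racemic | COC1=CC(=O)C1(O)c1cc(=O)cc(-c2ccc(OC)cc2OC)o1 | intermediate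
12 | 4-[6-(2,4-dimethoxyphenyl)-4-oxo-4H-pyran-2-yl]-3,4-dimethoxycyclobut-2-en-1-one, racemic | COC1=CC(=O)C1(OC)c1cc(=O)cc(-c2ccc(OC)cc2OC)o1 | intermediate
13 | (3Z)-4-[6-(2,4-dimethoxyphenyl)-4-oxo-4H-pyran-2-yl]-3,4-dimethoxybuta-1,3-dien-1-one (not isolated) | O=C=C/C(OC)=C(OC)\c1cc(=O)cc(-c2ccc(OC)cc2OC)o1 | intermediate
14 | 2-(2,4-dimethoxyphenyl)-7,8-dimethoxy-4aH-chromene-4,5-dione, racemic (not isolated) | COc1ccc(C2=CC(=O)C3C(=O)C=C(OC)C(OC)=C3O2)c(OC)c1 | intermediate
15 | 5-hydroxy-2',4',7,8-tetramethoxyflavone, 2-(2,4-dimethoxyphenyl)-5-hydroxy-7,8-dimethoxy-4H-chromen-4-one, achiral | COc1ccc(-c2cc(=O)c3c(O)cc(OC)c(OC)c3o2)c(OC)c1 | target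

**Step count and risks**

Total steps: 6. Longest linear sequence: 5 (steps 1, 2, 4, 5, 6); step 3 is the convergent branch.

Steps most likely to fail:

1. Step 6, the ring expansion. The vinylketene 13 could oligomerise faster than it closes onto the cross-conjugated, electron-poor pyranone double bond, or the ring could open with the pyranonyl group turned away from the ketene. In that case ring A would be bought instead of built. The fallback sets out from acid chloride 2, which would acylate 2'-hydroxy-3',4',6'-trimethoxyacetophenone A2 (pyridine, rt) to 2-acetyl-3,5,6-trimethoxyphenyl 2,4-dimethoxybenzoate F1. Baker–Venkataraman acyl transfer (KOH, pyridine, 50 °C) would give 1-(2,4-dimethoxyphenyl)-3-(2-hydroxy-3,4,6-trimethoxyphenyl)propane-1,3-dione F2. Cyclodehydration (H2SO4, AcOH) would give 2',4',5,7,8-pentamethoxyflavone A5, and BCl3 (CH2Cl2, −78 → 0 °C) would cleave the chelated 5-OMe, coming back to the route at 15.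

2. Step 4, the exchange and carbonyl addition. The reagent i-PrMgCl·LiCl could attack the pyranone instead of exchanging, or reagent 10 could add in conjugate fashion or displace methoxide on 9. In that case the four-membered ring would be made by a ketene–alkyne [2+2] cycloaddition instead of being taken from squarate. The fallback sets out from zinc reagent 5, whose MgCl2-promoted addition to ethyl glyoxylate would give ethyl 2-[6-(2,4-dimethoxyphenyl)-4-oxo-4H-pyran-2-yl]-2-hydroxyacetate F3. MeI/Ag2O would give its methyl ether, ethyl 2-[6-(2,4-dimethoxyphenyl)-4-oxo-4H-pyran-2-yl]-2-methoxyacetate F4. Mild hydrolysis (Me3SnOH, 1,2-dichloroethane, 80 °C) would give 2-[6-(2,4-dimethoxyphenyl)-4-oxo-4H-pyran-2-yl]-2-methoxyacetic acid F5, and oxalyl chloride would give 2-[6-(2,4-dimethoxyphenyl)-4-oxo-4H-pyran-2-yl]-2-methoxyacetyl chloride F6. Et3N would release 2-[6-(2,4-dimethoxyphenyl)-4-oxo-4H-pyran-2-yl]-2-methoxyethen-1-one F7, trapped in situ by methoxyacetylene. The ketene carbonyl carbon bonds to the unsubstituted alkyne carbon, so the cycloadduct is cyclobutenone 12, where the route is rejoined.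

3. Step 5, the O-methylation. The tertiary cyclobutenol could undergo retro-aldol-type ring opening or ring contraction before it is alkylated. In that case the methyl group would be introduced after the ring expansion. The fallback sets out from 11, which on thermolysis (degassed p-xylene, 138 °C, Ar) should give 2-(2,4-dimethoxyphenyl)-5,8-dihydroxy-7-methoxy-4H-chromen-4-one F8. Me3SiCHN2 in MeOH/PhMe should then methylate only the free 8-OH, the 5-OH being tied up in the hydrogen bond to C4=O, and so return to the route at 15.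

**Further compounds**

F1 | step 6 | 2-acetyl-3,5,6-trimethoxyphenyl 2,4-dimethoxybenzoate | CC(=O)c1c(OC)cc(OC)c(OC)c1OC(=O)c1ccc(OC)cc1OC
F2 | step 6 | 1-(2,4-dimethoxyphenyl)-3-(2-hydroxy-3,4,6-trimethoxyphenyl)propane-1,3-dione | COc1ccc(C(=O)CC(=O)c2c(OC)cc(OC)c(OC)c2O)c(OC)c1
F3 | step 4 | ethyl 2-[6-(2,4-dimethoxyphenyl)-4-oxo-4H-pyran-2-yl]-2-hydroxyacetate, racemic | CCOC(=O)C(O)c1cc(=O)cc(-c2ccc(OC)cc2OC)o1
F4 | step 4 | ethyl 2-[6-(2,4-dimethoxyphenyl)-4-oxo-4H-pyran-2-yl]-2-methoxyacetate, racemic | CCOC(=O)C(OC)c1cc(=O)cc(-c2ccc(OC)cc2OC)o1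
F5 | step 4 | 2-[6-(2,4-dimethoxyphenyl)-4-oxo-4H-pyran-2-yl]-2-methoxyacetic acid, racemic | COC(C(=O)O)c1cc(=O)cc(-c2ccc(OC)cc2OC)o1
F6 | step 4 | 2-[6-(2,4-dimethoxyphenyl)-4-oxo-4H-pyran-2-yl]-2-methoxyacetyl chloride, racemic | COC(C(=O)Cl)c1cc(=O)cc(-c2ccc(OC)cc2OC)o1
F7 | step 4 | 2-[6-(2,4-dimethoxyphenyl)-4-oxo-4H-pyran-2-yl]-2-methoxyethen-1-one | COC(=C=O)c1cc(=O)cc(-c2ccc(OC)cc2OC)o1
F8 | step 5 | 2-(2,4-dimethoxyphenyl)-5,8-dihydroxy-7-methoxy-4H-chromen-4-one | COc1ccc(-c2cc(=O)c3c(O)cc(OC)c(O)c3o2)c(OC)c1
A1 | direct plan | 1,2,3,5-tetramethoxybenzene | COc1cc(OC)c(OC)c(OC)c1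
A2 | direct plan | 2'-hydroxy-3',4',6'-trimethoxyacetophenone | CC(=O)c1c(OC)cc(OC)c(OC)c1O
A3 | direct plan | 2,4-dimethoxybenzaldehyde | COc1ccc(C=O)c(OC)c1
A4 | direct plan | (E)-2'-hydroxy-2,4,3',4',6'-pentamethoxychalcone | COc1ccc(/C=C/C(=O)c2c(OC)cc(OC)c(OC)c2O)c(OC)c1
A5 | direct plan | 2',4',5,7,8-pentamethoxyflavone | COc1ccc(-c2cc(=O)c3c(OC)cc(OC)c(OC)c3o2)c(OC)c1
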